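## The problem

The target is an achiral biflavone: a 5-hydroxy-7-methoxychromone (rings A and C) carries a 4-hydroxyphenyl group (ring B) on C2, and its C3 is bonded to E3 of a central benzene ring E. Ring E is also the 2-aryl group of a 5,7-dihydroxychromone (rings D and F), joined through E1 to C2'', and it bears a hydroxyl on E4. The hard bond is C3–E3: C3 sits between the C2 aryl group and the C4 carbonyl, and E3 sits next to the E4 oxygen, so joining two finished halves there means forming a tri-ortho-substituted biaryl axis. No stereocentre has to be set; what must be controlled is the regiochemistry of each ring-forming event and the differentiation of six phenolic oxygens, of which only O7 is methylated. The free polyphenol is sensitive to air and base, the phloroglucinol-type rings A and D are easily C-alkylated, and chromones open at C2 in hot hydroxide, so the oxygens should stay masked until one mild final operation that spares the O7 methyl ether. The enabling feature is the 1,3,4-pattern of ring E: oxygen on E4, the chromone carbon on the neighbouring E3, and an acyl-level carbon (C2'') on E1, para to the oxygen. That is the pattern a 2-pyrone-5-carboxylate (E1, E2, E5, E6 and the ester) leaves behind when an α-substituted ketene acetal (E3, E4 and its oxygen) adds across it and the lactone bridge is lost. The crowded C3–E3 bond can therefore be carried as the CH2–C3 bond of a chromon-3-ylacetic acid, made as an unstrained bond of an aliphatic keto ester before ring C or ring E exists.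

## Retrosynthesis

**22 from 21.** The four O–benzyl bonds and the O5–methyl bond are cut, leading back to the fully masked biflavone 21. Holding O5 as a methyl ether (not a benzyl ether) lets ring A come from a symmetrical trimethoxyarene with no selective alkylation. The O5 methyl is the only methyl ether peri to a chromone carbonyl, so chelation-assisted boron trihalide cleavage removes it together with the benzyl groups and leaves O7 methylated. The forward step must cleave five ethers completely in one operation.

**21 from 16 and 18.** Ring F is opened at O1''–C2'' to the o-hydroxyaryl 1,3-diketone 20, and 20 is cut at C2''–C3'' into benzoic acid 16 (activated as chloride 19) and acetophenone 18. This is the standard flavone construction and has no aurone or regiochemical ambiguity. It also uses exactly the carboxyl group that ring E acquires from the pyrone. Acid 16 holds rings A, B, C and E; 18 is one step from commercial 17. The forward reactions are a C-acylation of a phenoxide–enolate dianion and an acid cyclodehydration.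

**16 from 13.** Only functional groups change: the acid comes from methyl ester 15, and the E4 benzyl ether of 15 from the silyl ether 13 through phenol 14. The exchange is needed because an aryl silyl ether para to an ester would not survive hydroxide or the amide base used later; a benzyl ether does, and it leaves in the final step.

**13 from 9 and 10 (key disconnection).** Ring E is cut at E2–E3 and E4–E5. E3 and E4 go to the bis(silyl) ketene acetal 9; E1, E2, E5 and E6 with the ester go to methyl coumalate 10. The neighbouring cut, C3–E3 by cross-coupling, would force a hindered biaryl coupling and require two separately functionalised aromatic halves. Here ring E disappears altogether, one partner is purchased, and the hindered bond is already present in 9 as a side-chain bond. The forward reaction must be a regioselective inverse-demand cycloaddition of a bulky ketene acetal, followed by decarboxylation and aromatisation by loss of one silyloxy group.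

**9 from 7.** The two O–Si bonds are cut to give acetic acid 8, and 8 comes from methyl ester 7. Two identical silyl groups are chosen so that the later elimination has only one possible outcome.

**7 from 4 and 5.** Ring C is opened at O1–C2 to diketone 6, and 6 is cut at C2–C3 into keto ester 4 and aroyl chloride 5. Carrying the acetic acid arm as the ester end of a 4-aryl-4-oxobutanoate places the C3 substituent before ring C closes, so no preformed flavone has to be alkylated at its hindered C3. The forward steps are an enolate aroylation and a cyclodehydration.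

**4 from 1 and 2.** The aryl–acyl bond is cut to symmetrical 1 and the half-ester chloride 2, giving ketone 3, in which one ortho methyl ether is then removed. The symmetry of 1 removes any regiochemical question, and the single demethylation is directed by the new ketone.

**18 from 17.** Two O–benzyl bonds are cut. The hydroxyl hydrogen-bonded to the acetyl group is the least nucleophilic and stays free, which is what the later acylation and ring closure need.

## Roads not taken

Alternative 1: Ring C of the methoxy chromone is cut at C4–C4a and O1–C2, so that unprotected phloroglucinol A3 serves as ring A and keto ester A2 carries rings B, E, D and F. In the forward key step A3 and A2 are heated without catalyst; methanol is lost to an acylketene, which C-acylates A3, and cyclodehydration gives the 5,7-dihydroxy compound A1. O7 methylation and debenzylation would follow.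
- Merits: very convergent; A3 is symmetrical, so there is no regiochemical question; ring A needs no protecting group; methylation of A1 at O7 beside the chelated O5–H is as selective as the peri demethylation used in the chosen plan. The C3–E3 bond is again an sp3 bond in the precursor.
- Weak points: the melt needs about 250 °C, applied to a heavy, non-volatile α-aryl β-keto ester bearing four benzyl ethers and a chromone. Such esters also fragment by retro-Claisen cleavage. The acylketene from A2 is fully substituted and hindered, A3 can condense twice or through oxygen, and A2 itself requires an arylacetate that already contains chromone F.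
- Comparison: on step count this road is better. The chosen plan offers a ring-forming step at about 130 °C and keeps the most valuable intermediate out of a high-temperature melt.

Alternative 2: Ring A is cut at C4a–C5 and traced to a 2,3-diaryl-4-pyrone A5 bearing a 4-methoxy-2,4-dioxobutyl chain on C6. In the forward key step Mg(OMe)2 in methanol generates the extended enolate of A5, pyrone C5 attacks the chain ester, and ring A closes by Claisen condensation to the 5,7-dihydroxyflavone ester A4.
- Merits: the closure is mild and biomimetic, the resorcinol oxygenation pattern is inherent, O5 and O7 emerge free and easily told apart, and the benzoate on ring E of A4 would allow the same ring F endgame as the chosen route. In the mildness of ring A formation and the absence of a late demethylation this road is better.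
- Weak points: A5 must already contain the congested C3–E3 bond, now on a 4-pyrone, so the central problem is moved and not solved. Installing the β,δ-dicarbonyl chain needs dianion chemistry beside a benzoate ester. Polyketide-type chains of this kind can fold in other ways (aldol closure, pyrone opening by alkoxide).
- Comparison: the chosen plan obtains ring A in one acylation of a purchased arene and spends its key step on the C3–E3 problem itself.

Alternative 3: Ring F is cut at C4a''–C4'', C4''–C3'' and O1''–C2'', giving iodoarene triacetate A8, carbon monoxide A9 and ethynyl flavone A7. In the forward key step PdCl2(PPh3)2 and diethylamine couple A8, A9 and A7 to an ynone; the amine unmasks an ortho phenoxide, which closes onto the alkyne to give A6.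
- Merits: ring F arises in one step from three components, where the chosen route needs saponification, acylation and cyclodehydration. In convergence of the endgame this road is better.
- Weak points: A8 is a 2,6-dioxygenated, electron-rich iodoarene, so oxidative addition to zerovalent palladium and insertion of A9 are slow, and direct coupling of A8 with A7 without A9 (leading to a benzofuran) competes. The ynone can close 5-exo to an aurone instead of 6-endo. A7 still needs the hindered C3–E3 bond to be made by some other means.
- Comparison: the chosen plan has a longer but unambiguous diketone route to ring F, and it offers a solution to the C3–E3 bond, which this road leaves open.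

Key step: step 7

Assumption: the C3–E3 aryl–aryl axis carries no stereodescriptor in the target, so it is treated as configurationally undefined and no control of axial chirality is planned.

## Route

Step 1
Reactants: 1 1,3,5-trimethoxybenzene; 2 methyl 4-chloro-4-oxobutanoate
Product: 3 methyl 4-oxo-4-(2,4,6-trimethoxyphenyl)butanoate
Conditions: AlCl3, CH2Cl2, 0 °C
Reagents that add atoms: none
Why: Friedel–Crafts acylation of a symmetrical, threefold activated arene; all ring positions are equivalent and the aryl ketone formed is deactivated towards a second acylation.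

Step 2
Reactants: 3 methyl 4-oxo-4-(2,4,6-trimethoxyphenyl)butanoate
Product: 4 methyl 4-(2-hydroxy-4,6-dimethoxyphenyl)-4-oxobutanoate
Conditions: BCl3 (1.2 equiv), CH2Cl2, −78 → 0 °C; aq. work-up
Reagents that add atoms: none
Why: Chelation-directed ether cleavage: boron binds the ketone oxygen and dealkylates one ortho methyl ether through a six-membered chelate; the chelate then occupies the carbonyl, so the second ortho ether, the para ether and the ester should remain.

Step 3
Reactants: 4 methyl 4-(2-hydroxy-4,6-dimethoxyphenyl)-4-oxobutanoate; 5 4-(benzyloxy)benzoyl chloride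
Product: 6 methyl 3-[4-(benzyloxy)benzoyl]-4-(2-hydroxy-4,6-dimethoxyphenyl)-4-oxobutanoate (racemic, enolisable 1,3-diketone)
Conditions: LiN(SiMe3)2 (3.1 equiv), THF, −78 → −10 °C; then 5, −78 °C → rt
Reagents that add atoms: none
Why: Lithium-amide variant of the Baker–Venkataraman diketone synthesis: the phenoxide–ketone enolate dianion is aroylated at carbon, and any O-aroyl ester formed is shifted to carbon by the excess base; the ketone α-protons are more acidic than the ester α-protons, so the side-chain ester should stay a spectator.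

Step 4
Reactants: 6 methyl 3-[4-(benzyloxy)benzoyl]-4-(2-hydroxy-4,6-dimethoxyphenyl)-4-oxobutanoate
Product: 7 methyl 2-{2-[4-(benzyloxy)phenyl]-5,7-dimethoxy-4-oxo-4H-chromen-3-yl}acetate
Conditions: TsOH·H2O (cat.), PhMe, 100 °C
Reagents that add atoms: none
Why: Acid-catalysed cyclodehydration of an o-hydroxyaryl 1,3-diketone: the phenol adds to the aroyl carbonyl and water is lost, closing ring C with the acetate arm already on C3.

Step 5
Reactants: 7 methyl 2-{2-[4-(benzyloxy)phenyl]-5,7-dimethoxy-4-oxo-4H-chromen-3-yl}acetate
Product: 8 2-{2-[4-(benzyloxy)phenyl]-5,7-dimethoxy-4-oxo-4H-chromen-3-yl}acetic acid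
Conditions: LiOH, THF/H2O, rt; then aq. HCl
Reagents that add atoms: lithium hydroxide, [Li+].[OH-]
Why: Saponification of an unhindered methyl ester; the 2,3-disubstituted chromone should resist hydroxide attack at C2 at room temperature.

Step 6
Reactants: 8 2-{2-[4-(benzyloxy)phenyl]-5,7-dimethoxy-4-oxo-4H-chromen-3-yl}acetic acid
Product: 9 2-[4-(benzyloxy)phenyl]-3-[2,2-bis(tert-butyldimethylsilyloxy)ethenyl]-5,7-dimethoxy-4H-chromen-4-one
Conditions: LiN(iPr)2 (2.3 equiv), THF, −78 → −20 °C; TBSCl (2.5 equiv), DMPU, −78 °C → rt; pentane extraction without aqueous work-up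
Reagents that add atoms: tert-butyldimethylsilyl chloride, CC(C)(C)[Si](C)(C)Cl
Why: Double deprotonation of an arylacetic-type acid to its enediolate and O,O-disilylation (Ainsworth-type bis(silyl) ketene acetal synthesis); the polar cosolvent favours O- over C-silylation, and the hindered amide at low temperature should not add to the 2,3-disubstituted chromone.

Step 7
Reactants: 9 2-[4-(benzyloxy)phenyl]-3-[2,2-bis(tert-butyldimethylsilyloxy)ethenyl]-5,7-dimethoxy-4H-chromen-4-one; 10 methyl coumalate (methyl 2-oxo-2H-pyran-5-carboxylate)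
Product: 13 methyl 3-{2-[4-(benzyloxy)phenyl]-5,7-dimethoxy-4-oxo-4H-chromen-3-yl}-4-(tert-butyldimethylsilyloxy)benzoate, via bridged lactone 11 (not isolated), via cyclohexadiene 12 (not isolated)
Conditions: 10 (3 equiv), PhMe, 130 °C, sealed tube
Reagents that add atoms: none
Why: Inverse-electron-demand Diels–Alder reaction of a 2-pyrone with a ketene acetal, followed by cycloreversion and elimination; the closest known reaction type is the conversion of methyl coumalate into 4-alkoxybenzoates by enol ethers, ketals and orthoester-derived ketene acetals. The electron-rich C=C bond of 9 adds across C3 and C6 of 10 to give bridged lactone 11, which expels CO2 by retro-[4+2] reaction to diene 12, and 12 loses tert-butyldimethylsilanol by 1,2-elimination across E3–E4 to give the arene. Ring E is thus closed by an intermolecular [4+2] cycloaddition that forms both new ring bonds, E2–E3 and E4–E5, and no oxidant is needed because one silyloxy group leaves at the oxidation level of the missing double bond. The stereocentres of 11 and 12 are transient and vanish on aromatisation, so endo/exo and facial selectivity are irrelevant and the product has no stereocentre. The selectivity that matters is regiochemical: the nucleophilic CH carbon of 9 (future E3) must bond to pyrone C6 and the acetal carbon (future E4) to C3. Polarity should secure this, because C6 is activated by both the C5 ester and the vinylogous lactone carbonyl, while the CH carbon bears the largest HOMO coefficient of the ketene acetal. The two identical silyloxy groups make the choice of leaving group meaningless, and the ester ends on E1, para to the surviving silyl ether. The chromone C2=C3 bond should not compete as part of a diene because the C2 aryl group prevents an s-cis arrangement with the ketene acetal, and the benzyl and methyl ethers are inert at this temperature.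

Step 8
Reactants: 13 methyl 3-{2-[4-(benzyloxy)phenyl]-5,7-dimethoxy-4-oxo-4H-chromen-3-yl}-4-(tert-butyldimethylsilyloxy)benzoate
Product: 15 methyl 4-(benzyloxy)-3-{2-[4-(benzyloxy)phenyl]-5,7-dimethoxy-4-oxo-4H-chromen-3-yl}benzoate, via phenol 14 (not isolated)
Conditions: CsF, BnBr, DMF, rt
Reagents that add atoms: benzyl bromide, BrCc1ccccc1
Why: Fluoride cleaves the aryl silyl ether (the phenoxide para to an ester is a good leaving group from silicon), and the cesium phenoxide is benzylated in the same flask by Williamson alkylation.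

Step 9
Reactants: 15 methyl 4-(benzyloxy)-3-{2-[4-(benzyloxy)phenyl]-5,7-dimethoxy-4-oxo-4H-chromen-3-yl}benzoate
Product: 16 4-(benzyloxy)-3-{2-[4-(benzyloxy)phenyl]-5,7-dimethoxy-4-oxo-4H-chromen-3-yl}benzoic acid
Conditions: LiOH, THF/MeOH/H2O, 40 °C; then aq. HCl
Reagents that add atoms: lithium hydroxide, [Li+].[OH-]
Why: Saponification of a methyl benzoate that has no ortho substituent; benzyl and methyl ethers and the hindered chromone should be unaffected.

Step 10
Reactants: 17 2',4',6'-trihydroxyacetophenone
Product: 18 1-[2,4-bis(benzyloxy)-6-hydroxyphenyl]ethan-1-one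
Conditions: BnBr (2.1 equiv), K2CO3, acetone, reflux
Reagents that add atoms: benzyl bromide, BrCc1ccccc1
Why: Williamson benzylation; after the first two alkylations the remaining hydroxyl is hydrogen-bonded to the acetyl group and is the least nucleophilic, so the reaction should stop at the dibenzyl ether.

Step 11
Reactants: 16 4-(benzyloxy)-3-{2-[4-(benzyloxy)phenyl]-5,7-dimethoxy-4-oxo-4H-chromen-3-yl}benzoic acid; 18 1-[2,4-bis(benzyloxy)-6-hydroxyphenyl]ethan-1-one
Product: 20 1-[2,4-bis(benzyloxy)-6-hydroxyphenyl]-3-(4-(benzyloxy)-3-{2-[4-(benzyloxy)phenyl]-5,7-dimethoxy-4-oxo-4H-chromen-3-yl}phenyl)propane-1,3-dione, via acid chloride 19 (not isolated)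
Conditions: (COCl)2 (1.2 equiv), cat. DMF, CH2Cl2, 0 °C, evaporate; then 18, LiN(SiMe3)2 (3.1 equiv), THF, −78 °C → rt
Reagents that add atoms: none
Why: Acid chloride formation via the Vilsmeier intermediate, then C-aroylation of the lithium phenoxide–enolate dianion of 18 (lithium-amide variant of the Baker–Venkataraman synthesis); the third equivalent of base captures the acidic diketone as it forms and prevents double acylation.

Step 12
Reactants: 20 1-[2,4-bis(benzyloxy)-6-hydroxyphenyl]-3-(4-(benzyloxy)-3-{2-[4-(benzyloxy)phenyl]-5,7-dimethoxy-4-oxo-4H-chromen-3-yl}phenyl)propane-1,3-dione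
Product: 21 5,7-bis(benzyloxy)-2-(4-(benzyloxy)-3-{2-[4-(benzyloxy)phenyl]-5,7-dimethoxy-4-oxo-4H-chromen-3-yl}phenyl)-4H-chromen-4-one
Conditions: TsOH·H2O (cat.), PhMe, 90 °C
Reagents that add atoms: none
Why: Acid-catalysed cyclodehydration of the o-hydroxyaryl 1,3-diketone closes ring F (O1''–C2''); partial loss of the peri benzyl group would be harmless because the next step removes all benzyl groups.

Step 13
Reactants: 21 5,7-bis(benzyloxy)-2-(4-(benzyloxy)-3-{2-[4-(benzyloxy)phenyl]-5,7-dimethoxy-4-oxo-4H-chromen-3-yl}phenyl)-4H-chromen-4-one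
Product: 22 5,7-dihydroxy-2-{4-hydroxy-3-[5-hydroxy-2-(4-hydroxyphenyl)-7-methoxy-4-oxo-4H-chromen-3-yl]phenyl}-4H-chromen-4-one (target)
Conditions: BCl3 (excess), C6HMe5, CH2Cl2, −78 °C → rt; MeOH quench
Reagents that add atoms: none
Why: Lewis-acid ether cleavage: BCl3 removes the four aryl benzyl ethers at low temperature, with pentamethylbenzene trapping the benzyl cations, and on warming it cleaves the O5 methyl ether through the chelate with the C4 carbonyl; the O7 methyl ether lacks this assistance and should persist.

## Compound list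

1 | 1,3,5-trimethoxybenzene | COc1cc(OC)cc(OC)c1 | starting material
2 | methyl 4-chloro-4-oxobutanoate | COC(=O)CCC(=O)Cl | starting material
3 | methyl 4-oxo-4-(2,4,6-trimethoxyphenyl)butanoate | COC(=O)CCC(=O)c1c(OC)cc(OC)cc1OC | intermediate
4 | methyl 4-(2-hydroxy-4,6-dimethoxyphenyl)-4-oxobutanoate | COC(=O)CCC(=O)c1c(O)cc(OC)cc1OC | intermediate
5 | 4-(benzyloxy)benzoyl chloride | O=C(Cl)c1ccc(OCc2ccccc2)cc1 | starting material
6 | methyl 3-[4-(benzyloxy)benzoyl]-4-(2-hydroxy-4,6-dimethoxyphenyl)-4-oxobutanoate (racemic) | COC(=O)CC(C(=O)c1ccc(OCc2ccccc2)cc1)C(=O)c1c(O)cc(OC)cc1OC | intermediate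
7 | methyl 2-{2-[4-(benzyloxy)phenyl]-5,7-dimethoxy-4-oxo-4H-chromen-3-yl}acetate | COC(=O)Cc1c(-c2ccc(OCc3ccccc3)cc2)oc2cc(OC)cc(OC)c2c1=O | intermediate
8 | 2-{2-[4-(benzyloxy)phenyl]-5,7-dimethoxy-4-oxo-4H-chromen-3-yl}acetic acid | OC(=O)Cc1c(-c2ccc(OCc3ccccc3)cc2)oc2cc(OC)cc(OC)c2c1=O | intermediate
9 | 2-[4-(benzyloxy)phenyl]-3-[2,2-bis(tert-butyldimethylsilyloxy)ethenyl]-5,7-dimethoxy-4H-chromen-4-one | COc1cc(OC)c2c(=O)c(C=C(O[Si](C)(C)C(C)(C)C)O[Si](C)(C)C(C)(C)C)c(-c3ccc(OCc4ccccc4)cc3)oc2c1 | intermediate
10 | methyl coumalate (methyl 2-oxo-2H-pyran-5-carboxylate) | COC(=O)C1=COC(=O)C=C1 | starting material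
11 | methyl 7-{2-[4-(benzyloxy)phenyl]-5,7-dimethoxy-4-oxo-4H-chromen-3-yl}-8,8-bis(tert-butyldimethylsilyloxy)-3-oxo-2-oxabicyclo[2.2.2]oct-5-ene-6-carboxylate (transient, mixture of diastereomers, configuration immaterial) | COC(=O)C1=CC2C(=O)OC1C(c1c(-c3ccc(OCc4ccccc4)cc3)oc3cc(OC)cc(OC)c3c1=O)C2(O[Si](C)(C)C(C)(C)C)O[Si](C)(C)C(C)(C)C | intermediate
12 | methyl 3-{2-[4-(benzyloxy)phenyl]-5,7-dimethoxy-4-oxo-4H-chromen-3-yl}-4,4-bis(tert-butyldimethylsilyloxy)cyclohexa-1,5-diene-1-carboxylate (transient, racemic) | COC(=O)C1=CC(c2c(-c3ccc(OCc4ccccc4)cc3)oc3cc(OC)cc(OC)c3c2=O)C(O[Si](C)(C)C(C)(C)C)(O[Si](C)(C)C(C)(C)C)C=C1 | intermediate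
13 | methyl 3-{2-[4-(benzyloxy)phenyl]-5,7-dimethoxy-4-oxo-4H-chromen-3-yl}-4-(tert-butyldimethylsilyloxy)benzoate | COC(=O)c1ccc(O[Si](C)(C)C(C)(C)C)c(-c2c(-c3ccc(OCc4ccccc4)cc3)oc3cc(OC)cc(OC)c3c2=O)c1 | intermediate
14 | methyl 3-{2-[4-(benzyloxy)phenyl]-5,7-dimethoxy-4-oxo-4H-chromen-3-yl}-4-hydroxybenzoate | COC(=O)c1ccc(O)c(-c2c(-c3ccc(OCc4ccccc4)cc3)oc3cc(OC)cc(OC)c3c2=O)c1 | intermediate
15 | methyl 4-(benzyloxy)-3-{2-[4-(benzyloxy)phenyl]-5,7-dimethoxy-4-oxo-4H-chromen-3-yl}benzoate | COC(=O)c1ccc(OCc2ccccc2)c(-c2c(-c3ccc(OCc4ccccc4)cc3)oc3cc(OC)cc(OC)c3c2=O)c1 | intermediate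
16 | 4-(benzyloxy)-3-{2-[4-(benzyloxy)phenyl]-5,7-dimethoxy-4-oxo-4H-chromen-3-yl}benzoic acid | OC(=O)c1ccc(OCc2ccccc2)c(-c2c(-c3ccc(OCc4ccccc4)cc3)oc3cc(OC)cc(OC)c3c2=O)c1 | intermediate
17 | 2',4',6'-trihydroxyacetophenone | CC(=O)c1c(O)cc(O)cc1O | starting material
18 | 1-[2,4-bis(benzyloxy)-6-hydroxyphenyl]ethan-1-one | CC(=O)c1c(O)cc(OCc2ccccc2)cc1OCc1ccccc1 | intermediate
19 | 4-(benzyloxy)-3-{2-[4-(benzyloxy)phenyl]-5,7-dimethoxy-4-oxo-4H-chromen-3-yl}benzoyl chloride | O=C(Cl)c1ccc(OCc2ccccc2)c(-c2c(-c3ccc(OCc4ccccc4)cc3)oc3cc(OC)cc(OC)c3c2=O)c1 | intermediate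
20 | 1-[2,4-bis(benzyloxy)-6-hydroxyphenyl]-3-(4-(benzyloxy)-3-{2-[4-(benzyloxy)phenyl]-5,7-dimethoxy-4-oxo-4H-chromen-3-yl}phenyl)propane-1,3-dione | O=C(CC(=O)c1ccc(OCc2ccccc2)c(-c2c(-c3ccc(OCc4ccccc4)cc3)oc3cc(OC)cc(OC)c3c2=O)c1)c1c(O)cc(OCc2ccccc2)cc1OCc1ccccc1 | intermediate
21 | 5,7-bis(benzyloxy)-2-(4-(benzyloxy)-3-{2-[4-(benzyloxy)phenyl]-5,7-dimethoxy-4-oxo-4H-chromen-3-yl}phenyl)-4H-chromen-4-one | COc1cc(OC)c2c(=O)c(-c3cc(-c4cc(=O)c5c(OCc6ccccc6)cc(OCc6ccccc6)cc5o4)ccc3OCc3ccccc3)c(-c3ccc(OCc4ccccc4)cc3)oc2c1 | intermediate
22 | 5,7-dihydroxy-2-{4-hydroxy-3-[5-hydroxy-2-(4-hydroxyphenyl)-7-methoxy-4-oxo-4H-chromen-3-yl]phenyl}-4H-chromen-4-one | COc1cc(O)c2c(=O)c(-c3cc(-c4cc(=O)c5c(O)cc(O)cc5o4)ccc3O)c(-c3ccc(O)cc3)oc2c1 | target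

## Step count and least certain steps

Total steps: 13. Longest linear sequence: 12 steps (steps 1–9 and 11–13); step 10 prepares the side fragment 18.

**Step 7 (key step).** The twisted chromone, with its C2 aryl and C4 carbonyl flanking the reacting CH carbon, may slow the cycloaddition so much that thermal dimerisation of the pyrone dominates. The addition may also stop after Michael-type attack at C6 and open the pyrone instead of closing the second bond. The silanol released on aromatisation can protonate unreacted ketene acetal back to the silyl ester; a silylating scavenger such as N,O-bis(trimethylsilyl)acetamide would counter this. The fallback forms the C3–E3 bond by cross-coupling instead of ring construction; it sets out from 5 and comes back to the route at 15. The lithium dianion of commercial 1-(2-hydroxy-4,6-dimethoxyphenyl)ethan-1-one is aroylated with 5 to give 1-[4-(benzyloxy)phenyl]-3-(2-hydroxy-4,6-dimethoxyphenyl)propane-1,3-dione F1, which TsOH closes to 2-[4-(benzyloxy)phenyl]-5,7-dimethoxy-4H-chromen-4-one F2. Lithiation of F2 at C3 with LiN(iPr)2 at −78 °C and an iodine quench give 2-[4-(benzyloxy)phenyl]-3-iodo-5,7-dimethoxy-4H-chromen-4-one F3. Separately, commercial methyl 3-bromo-4-hydroxybenzoate is benzylated to methyl 4-(benzyloxy)-3-bromobenzoate F4, and Miyaura borylation (bis(pinacolato)diboron, PdCl2(dppf), KOAc) gives methyl 4-(benzyloxy)-3-(4,4,5,5-tetramethyl-1,3,2-dioxaborolan-2-yl)benzoate F5. Suzuki–Miyaura coupling of F3 with F5 (Pd(OAc)2, SPhos, K3PO4, toluene/water) then gives 15.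

**Step 6.** The second deprotonation may be incomplete, the enediolate may be silylated partly on carbon, the amide base may attack the chromone, or the ketene acetal may hydrolyse during isolation. The fallback keeps lithium amides away from the chromone. It sets out from 8, which is converted with TBSCl and imidazole into tert-butyldimethylsilyl 2-{2-[4-(benzyloxy)phenyl]-5,7-dimethoxy-4-oxo-4H-chromen-3-yl}acetate F6. Soft enolisation of F6 with TBSOTf and Et3N in CH2Cl2 then comes back to the route at 9.

**Step 11.** Oxalyl chloride may activate the electron-rich chromone carbonyl as well as the acid. The dianion of 18, hindered by its ortho benzyloxy group, may be acylated slowly or on oxygen, and a second acylation may follow. The fallback separates O-acylation from the carbon–carbon bond formation and sets out from 16 and 18. Carbodiimide esterification (EDC, DMAP, CH2Cl2) gives 2-acetyl-3,5-bis(benzyloxy)phenyl 4-(benzyloxy)-3-{2-[4-(benzyloxy)phenyl]-5,7-dimethoxy-4-oxo-4H-chromen-3-yl}benzoate F7. A Baker–Venkataraman acyl shift with KOtBu in THF then comes back to the route at 20.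

**Step 13.** Boron chelates of the partly deprotected polyphenol may precipitate before the O5 methyl ether is cleaved. Benzyl cations may C-alkylate ring D if trapping is too slow, and prolonged warming could begin to erode the O7 methyl ether. The fallback splits the deprotection into two mechanistically different stages and sets out from 21. Hydrogenolysis (H2, Pd/C, THF/MeOH) gives 2-{4-hydroxy-3-[2-(4-hydroxyphenyl)-5,7-dimethoxy-4-oxo-4H-chromen-3-yl]phenyl}-5,7-dihydroxy-4H-chromen-4-one F8. Chelation-controlled demethylation of F8 at O5 with AlCl3 in MeCN then comes back to the route at 22.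

## Further compounds

F1 | step 7 | 1-[4-(benzyloxy)phenyl]-3-(2-hydroxy-4,6-dimethoxyphenyl)propane-1,3-dione | COc1cc(O)c(C(=O)CC(=O)c2ccc(OCc3ccccc3)cc2)c(OC)c1
F2 | step 7 | 2-[4-(benzyloxy)phenyl]-5,7-dimethoxy-4H-chromen-4-one | COc1cc(OC)c2c(=O)cc(-c3ccc(OCc4ccccc4)cc3)oc2c1
F3 | step 7 | 2-[4-(benzyloxy)phenyl]-3-iodo-5,7-dimethoxy-4H-chromen-4-one | COc1cc(OC)c2c(=O)c(I)c(-c3ccc(OCc4ccccc4)cc3)oc2c1
F4 | step 7 | methyl 4-(benzyloxy)-3-bromobenzoate | COC(=O)c1ccc(OCc2ccccc2)c(Br)c1
F5 | step 7 | methyl 4-(benzyloxy)-3-(4,4,5,5-tetramethyl-1,3,2-dioxaborolan-2-yl)benzoate | COC(=O)c1ccc(OCc2ccccc2)c(B2OC(C)(C)C(C)(C)O2)c1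
F6 | step 6 | tert-butyldimethylsilyl 2-{2-[4-(benzyloxy)phenyl]-5,7-dimethoxy-4-oxo-4H-chromen-3-yl}acetate | CC(C)(C)[Si](C)(C)OC(=O)Cc1c(-c2ccc(OCc3ccccc3)cc2)oc2cc(OC)cc(OC)c2c1=O
F7 | step 11 | 2-acetyl-3,5-bis(benzyloxy)phenyl 4-(benzyloxy)-3-{2-[4-(benzyloxy)phenyl]-5,7-dimethoxy-4-oxo-4H-chromen-3-yl}benzoate | CC(=O)c1c(OC(=O)c2ccc(OCc3ccccc3)c(-c3c(-c4ccc(OCc5ccccc5)cc4)oc4cc(OC)cc(OC)c4c3=O)c2)cc(OCc2ccccc2)cc1OCc1ccccc1
F8 | step 13 | 2-{4-hydroxy-3-[2-(4-hydroxyphenyl)-5,7-dimethoxy-4-oxo-4H-chromen-3-yl]phenyl}-5,7-dihydroxy-4H-chromen-4-one | COc1cc(OC)c2c(=O)c(-c3cc(-c4cc(=O)c5c(O)cc(O)cc5o4)ccc3O)c(-c3ccc(O)cc3)oc2c1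
A1 | alternative 1 | 5,7-bis(benzyloxy)-2-(4-(benzyloxy)-3-{2-[4-(benzyloxy)phenyl]-5,7-dihydroxy-4-oxo-4H-chromen-3-yl}phenyl)-4H-chromen-4-one | Oc1cc(O)c2c(=O)c(-c3cc(-c4cc(=O)c5c(OCc6ccccc6)cc(OCc6ccccc6)cc5o4)ccc3OCc3ccccc3)c(-c3ccc(OCc4ccccc4)cc3)oc2c1
A2 | alternative 1 | methyl 2-{2-(benzyloxy)-5-[5,7-bis(benzyloxy)-4-oxo-4H-chromen-2-yl]phenyl}-3-[4-(benzyloxy)phenyl]-3-oxopropanoate (racemic) | COC(=O)C(C(=O)c1ccc(OCc2ccccc2)cc1)c1cc(-c2cc(=O)c3c(OCc4ccccc4)cc(OCc4ccccc4)cc3o2)ccc1OCc1ccccc1
A3 | alternative 1 | phloroglucinol | Oc1cc(O)cc(O)c1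
A4 | alternative 2 | methyl 4-(benzyloxy)-3-{2-[4-(benzyloxy)phenyl]-5,7-dihydroxy-4-oxo-4H-chromen-3-yl}benzoate | COC(=O)c1ccc(OCc2ccccc2)c(-c2c(-c3ccc(OCc4ccccc4)cc3)oc3cc(O)cc(O)c3c2=O)c1
A5 | alternative 2 | methyl 4-(benzyloxy)-3-{2-[4-(benzyloxy)phenyl]-6-(4-methoxy-2,4-dioxobutyl)-4-oxo-4H-pyran-3-yl}benzoate | COC(=O)CC(=O)Cc1cc(=O)c(-c2cc(C(=O)OC)ccc2OCc2ccccc2)c(-c2ccc(OCc3ccccc3)cc2)o1
A6 | alternative 3 | 5-(benzyloxy)-3-{2-(benzyloxy)-5-[5,7-dihydroxy-4-oxo-4H-chromen-2-yl]phenyl}-2-[4-(benzyloxy)phenyl]-7-methoxy-4H-chromen-4-one | COc1cc(OCc2ccccc2)c2c(=O)c(-c3cc(-c4cc(=O)c5c(O)cc(O)cc5o4)ccc3OCc3ccccc3)c(-c3ccc(OCc4ccccc4)cc3)oc2c1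
A7 | alternative 3 | 5-(benzyloxy)-3-[2-(benzyloxy)-5-ethynylphenyl]-2-[4-(benzyloxy)phenyl]-7-methoxy-4H-chromen-4-one | COc1cc(OCc2ccccc2)c2c(=O)c(-c3cc(C#C)ccc3OCc3ccccc3)c(-c3ccc(OCc4ccccc4)cc3)oc2c1
A8 | alternative 3 | 2-iodobenzene-1,3,5-triyl triacetate | CC(=O)Oc1cc(OC(C)=O)c(I)c(OC(C)=O)c1
A9 | alternative 3 | carbon monoxide | [C-]#[O+]
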